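The route rests on disconnecting the C4–C4a bond of ring C, leaving an O1–C2 aryl ether that already holds the (S)-stereocentre. The key step, an intramolecular Friedel–Crafts acylation of a mixed anhydride, closes ring C and installs the C4 ketone in one operation. It exploits the symmetry of the phloroglucinol-derived ring A: the two carbons ortho to O1 (future C4a and C8) are equivalent, so only one chromanone can form. The precursor is (S)-3-(3-bromo-5-iodo-4-methoxyphenyl)-3-[3,5-bis(tert-butyldimethylsilyloxy)phenoxy]propanoic acid, made by asymmetric transfer hydrogenation and Mitsunobu inversion. Its iodide and bromide later carry the alkenol and prenyl side chains of ring B.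

Key step: step 8

Remark on the chemistry: the target's only stereocentre, C2, is (S); the (R,R)-TsDPEN ruthenium catalyst is assumed to reduce the aryl β-keto ester to the (R)-carbinol, as it does aryl alkyl ketones, and the Mitsunobu inversion then gives (S).

Step 1
Reactants: 1 methyl 3-bromo-4-hydroxybenzoate
Product: 2 methyl 3-bromo-4-hydroxy-5-iodobenzoate
Conditions: NIS (1.05 equiv), TsOH·H2O (10 mol %), MeCN, rt
Reagents that add atoms: N-iodosuccinimide, O=C1CCC(=O)N1I
Why: Electrophilic aromatic iodination, in which the phenol directs the iodonium source to its only free ortho carbon because the para position is blocked by the ester.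

Step 2
Reactants: 2 methyl 3-bromo-4-hydroxy-5-iodobenzoate
Product: 3 methyl 3-bromo-5-iodo-4-methoxybenzoate
Conditions: MeI, K2CO3, DMF, rt
Reagents that add atoms: iodomethane, CI
Why: Williamson O-methylation of an acidic, doubly ortho-halogenated phenol, which also prevents any later cyclisation of a free phenol onto the neighbouring alkyne.

Step 3
Reactants: 3 methyl 3-bromo-5-iodo-4-methoxybenzoate; 4 tert-butyl acetate
Product: 6 tert-butyl 3-(3-bromo-5-iodo-4-methoxyphenyl)-3-oxopropanoate, via lithium enolate 5 (not isolated)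
Conditions: 4 (2.6 equiv), LiN(iPr)2 (2.5 equiv), THF, −78 °C; then 3, −78 → −20 °C; aq. NH4Cl
Reagents that add atoms: none
Why: Crossed Claisen condensation, in which the preformed ester enolate acylates on the methyl ester while the excess enolate absorbs the acidic proton of the β-keto ester, the amide base being fully consumed before the aryl halide is added.

Step 4
Reactants: 6 tert-butyl 3-(3-bromo-5-iodo-4-methoxyphenyl)-3-oxopropanoate
Product: 7 tert-butyl (R)-3-(3-bromo-5-iodo-4-methoxyphenyl)-3-hydroxypropanoate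
Conditions: RuCl(p-cymene)[(R,R)-TsDPEN] (1 mol %), HCO2H/Et3N (5:2), EtOAc, 40 °C
Reagents that add atoms: none
Why: Noyori asymmetric transfer hydrogenation, in which the (R,R)-diamine ligand and the CH–π contact between the cymene ligand and the aryl group direct hydride to one face of the ketone and should give the (R)-carbinol without touching the aryl halides.

Step 5
Reactants: 8 phloroglucinol
Product: 9 3,5-bis(tert-butyldimethylsilyloxy)phenol
Conditions: TBSCl (2.0 equiv), imidazole (4 equiv), DMF, 0 °C → rt; chromatography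
Reagents that add atoms: tert-butyldimethylsilyl chloride, CC(C)(C)[Si](C)(C)Cl
Why: Statistical O-silylation of a symmetric triol, from which the bis-ether should be separable while the mono- and tris-silylated material can be recycled.

Step 6
Reactants: 7 tert-butyl (R)-3-(3-bromo-5-iodo-4-methoxyphenyl)-3-hydroxypropanoate; 9 3,5-bis(tert-butyldimethylsilyloxy)phenol
Product: 10 tert-butyl (S)-3-(3-bromo-5-iodo-4-methoxyphenyl)-3-[3,5-bis(tert-butyldimethylsilyloxy)phenoxy]propanoate
Conditions: PPh3 (1.5 equiv), DIAD (1.5 equiv, slow addition), toluene, 0 °C → rt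
Reagents that add atoms: none
Why: Mitsunobu etherification, in which the phenoxide displaces the oxyphosphonium group by SN2 with inversion (R → S), the electron-poor dihaloaryl group disfavouring ionisation and the cold, non-polar medium restraining β-elimination.

Step 7
Reactants: 10 tert-butyl (S)-3-(3-bromo-5-iodo-4-methoxyphenyl)-3-[3,5-bis(tert-butyldimethylsilyloxy)phenoxy]propanoate
Product: 12 (S)-3-(3-bromo-5-iodo-4-methoxyphenyl)-3-[3,5-bis(tert-butyldimethylsilyloxy)phenoxy]propanoic acid, via trimethylsilyl ester 11 (not isolated)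
Conditions: TMSOTf (2 equiv), 2,6-lutidine (3 equiv), CH2Cl2, 0 °C; then aq. citrate buffer (pH 4)
Reagents that add atoms: none
Why: Silyl triflate-mediated cleavage of a tert-butyl ester, in which O-silylation releases the tert-butyl group as the alkene in a base-buffered medium, so that no lasting tert-butyl cation alkylates the electron-rich ring and no hydroxide provokes β-elimination or desilylation.

Step 8
Reactants: 12 (S)-3-(3-bromo-5-iodo-4-methoxyphenyl)-3-[3,5-bis(tert-butyldimethylsilyloxy)phenoxy]propanoic acid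
Product: 14 (S)-2-(3-bromo-5-iodo-4-methoxyphenyl)-5,7-bis(tert-butyldimethylsilyloxy)chroman-4-one, via acyl trifluoroacetate 13 (not isolated)
Conditions: (CF3CO)2O (1.3 equiv), CH2Cl2, 0 °C → rt; cold aq. NaHCO3
Reagents that add atoms: none
Why: Trifluoroacetic anhydride converts the acid into acyl trifluoroacetate 13, whose acyl carbon is attacked by the ring A carbon ortho to O1 (para to one silyloxy group, ortho to the other) to give an arenium ion that rearomatises by proton loss, forming the C4–C4a bond. The closest known reaction type is the intramolecular Friedel–Crafts acylation of 3-aryloxypropanoic acids to chroman-4-ones. Ring C closes in a 6-exo-trig mode, the carbonyl oxygen remaining outside the new ring. No stereocentre is created; C2, set by the Mitsunobu inversion of step 6, is a spectator. The step needs regioselectivity and preservation of the C2 configuration: the tether reaches only the two symmetry-equivalent ortho carbons (future C4a and C8), and the dihalogenated ring B, whose methoxy group is forced out of the ring plane, stabilises a benzylic cation too poorly for the C2–O1 bond to ionise in a cold, weakly acidic medium. Near-stoichiometric anhydride limits intermolecular trifluoroacetylation, and the new ketone deactivates ring A against a second acylation.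

Step 9
Reactants: 14 (S)-2-(3-bromo-5-iodo-4-methoxyphenyl)-5,7-bis(tert-butyldimethylsilyloxy)chroman-4-one; 15 2-methyl-3-butyn-2-ol
Product: 16 (S)-2-[3-bromo-5-(3-hydroxy-3-methylbut-1-yn-1-yl)-4-methoxyphenyl]-5,7-bis(tert-butyldimethylsilyloxy)chroman-4-one
Conditions: PdCl2(PPh3)2 (3 mol %), CuI (5 mol %), Et3N (3 equiv), THF, rt
Reagents that add atoms: none
Why: Sonogashira coupling, in which zerovalent palladium inserts into the C–I bond far faster than into the C–Br bond at room temperature, so only the iodide should be alkynylated while the short, cold exposure to a tertiary amine leaves C2 untouched.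

Step 10
Reactants: 16 (S)-2-[3-bromo-5-(3-hydroxy-3-methylbut-1-yn-1-yl)-4-methoxyphenyl]-5,7-bis(tert-butyldimethylsilyloxy)chroman-4-one; 17 tributyl(3-methylbut-2-en-1-yl)stannane
Product: 18 (S)-5,7-bis(tert-butyldimethylsilyloxy)-2-[3-(3-hydroxy-3-methylbut-1-yn-1-yl)-4-methoxy-5-(3-methylbut-2-en-1-yl)phenyl]chroman-4-one
Conditions: Pd(PPh3)4 (5 mol %), toluene, 100 °C; aq. KF work-up
Reagents that add atoms: none
Why: Stille (Migita–Kosugi) allylation of the aryl bromide under neutral conditions, in which reductive elimination from the arylpalladium prenyl intermediate at its unsubstituted terminus should give the linear prenyl arene without exposing the silyl ethers, the free alcohol or C2 to base.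

Step 11
Reactants: 18 (S)-5,7-bis(tert-butyldimethylsilyloxy)-2-[3-(3-hydroxy-3-methylbut-1-yn-1-yl)-4-methoxy-5-(3-methylbut-2-en-1-yl)phenyl]chroman-4-one
Product: 19 (S)-5,7-bis(tert-butyldimethylsilyloxy)-2-{3-[(Z)-3-hydroxy-3-methylbut-1-en-1-yl]-4-methoxy-5-(3-methylbut-2-en-1-yl)phenyl}chroman-4-one
Conditions: H2 (1 atm), Pd/CaCO3 poisoned with Pb(OAc)2, quinoline, EtOAc, rt, stopped after 1 equiv H2
Reagents that add atoms: none
Why: Lindlar semihydrogenation, in which syn delivery of hydrogen on the poisoned palladium surface should give the Z-alkene while the trisubstituted prenyl alkene and the aryl ketone are not reduced.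

Step 12
Reactants: 19 (S)-5,7-bis(tert-butyldimethylsilyloxy)-2-{3-[(Z)-3-hydroxy-3-methylbut-1-en-1-yl]-4-methoxy-5-(3-methylbut-2-en-1-yl)phenyl}chroman-4-one
Product: 20 (S)-5,7-dihydroxy-2-{3-[(Z)-3-hydroxy-3-methylbut-1-en-1-yl]-4-methoxy-5-(3-methylbut-2-en-1-yl)phenyl}chroman-4-one (CNP0223123.2)
Conditions: Bu4NF (2.4 equiv), AcOH (2.4 equiv), THF, 0 °C
Reagents that add atoms: none
Why: Fluoride-mediated cleavage of the two aryl silyl ethers, buffered with acetic acid so that neither base-induced retro-oxa-Michael opening of ring C (racemisation of C2) nor acid-induced ionisation of the Z-allylic tertiary alcohol should occur.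

Compound list
1 | methyl 3-bromo-4-hydroxybenzoate | COC(=O)c1ccc(O)c(Br)c1 | starting material
2 | methyl 3-bromo-4-hydroxy-5-iodobenzoate | COC(=O)c1cc(Br)c(O)c(I)c1 | intermediate
3 | methyl 3-bromo-5-iodo-4-methoxybenzoate | COC(=O)c1cc(Br)c(OC)c(I)c1 | intermediate
4 | tert-butyl acetate | CC(=O)OC(C)(C)C | starting material
5 | lithium enolate of tert-butyl acetate | [Li]OC(=C)OC(C)(C)C | intermediate (not isolated)
6 | tert-butyl 3-(3-bromo-5-iodo-4-methoxyphenyl)-3-oxopropanoate | COc1c(I)cc(C(=O)CC(=O)OC(C)(C)C)cc1Br | intermediate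
7 | tert-butyl (R)-3-(3-bromo-5-iodo-4-methoxyphenyl)-3-hydroxypropanoate | COc1c(I)cc([C@H](O)CC(=O)OC(C)(C)C)cc1Br | intermediate
8 | phloroglucinol | Oc1cc(O)cc(O)c1 | starting material
9 | 3,5-bis(tert-butyldimethylsilyloxy)phenol | CC(C)(C)[Si](C)(C)Oc1cc(O)cc(O[Si](C)(C)C(C)(C)C)c1 | intermediate
10 | tert-butyl (S)-3-(3-bromo-5-iodo-4-methoxyphenyl)-3-[3,5-bis(tert-butyldimethylsilyloxy)phenoxy]propanoate | COc1c(I)cc([C@@H](Oc2cc(O[Si](C)(C)C(C)(C)C)cc(O[Si](C)(C)C(C)(C)C)c2)CC(=O)OC(C)(C)C)cc1Br | intermediate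
11 | trimethylsilyl (S)-3-(3-bromo-5-iodo-4-methoxyphenyl)-3-[3,5-bis(tert-butyldimethylsilyloxy)phenoxy]propanoate | COc1c(I)cc([C@@H](Oc2cc(O[Si](C)(C)C(C)(C)C)cc(O[Si](C)(C)C(C)(C)C)c2)CC(=O)O[Si](C)(C)C)cc1Br | intermediate (not isolated)
12 | (S)-3-(3-bromo-5-iodo-4-methoxyphenyl)-3-[3,5-bis(tert-butyldimethylsilyloxy)phenoxy]propanoic acid | COc1c(I)cc([C@@H](Oc2cc(O[Si](C)(C)C(C)(C)C)cc(O[Si](C)(C)C(C)(C)C)c2)CC(=O)O)cc1Br | intermediate (key-step precursor)
13 | (S)-3-(3-bromo-5-iodo-4-methoxyphenyl)-3-[3,5-bis(tert-butyldimethylsilyloxy)phenoxy]propanoic trifluoroacetic anhydride | COc1c(I)cc([C@@H](Oc2cc(O[Si](C)(C)C(C)(C)C)cc(O[Si](C)(C)C(C)(C)C)c2)CC(=O)OC(=O)C(F)(F)F)cc1Br | intermediate (not isolated)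
14 | (S)-2-(3-bromo-5-iodo-4-methoxyphenyl)-5,7-bis(tert-butyldimethylsilyloxy)chroman-4-one | COc1c(I)cc([C@@H]2CC(=O)c3c(O[Si](C)(C)C(C)(C)C)cc(O[Si](C)(C)C(C)(C)C)cc3O2)cc1Br | intermediate (key-step product)
15 | 2-methyl-3-butyn-2-ol | CC(C)(O)C#C | starting material
16 | (S)-2-[3-bromo-5-(3-hydroxy-3-methylbut-1-yn-1-yl)-4-methoxyphenyl]-5,7-bis(tert-butyldimethylsilyloxy)chroman-4-one | COc1c(C#CC(C)(C)O)cc([C@@H]2CC(=O)c3c(O[Si](C)(C)C(C)(C)C)cc(O[Si](C)(C)C(C)(C)C)cc3O2)cc1Br | intermediate
17 | tributyl(3-methylbut-2-en-1-yl)stannane | CCCC[Sn](CCCC)(CCCC)CC=C(C)C | starting material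
18 | (S)-5,7-bis(tert-butyldimethylsilyloxy)-2-[3-(3-hydroxy-3-methylbut-1-yn-1-yl)-4-methoxy-5-(3-methylbut-2-en-1-yl)phenyl]chroman-4-one | COc1c(C#CC(C)(C)O)cc([C@@H]2CC(=O)c3c(O[Si](C)(C)C(C)(C)C)cc(O[Si](C)(C)C(C)(C)C)cc3O2)cc1CC=C(C)C | intermediate
19 | (S)-5,7-bis(tert-butyldimethylsilyloxy)-2-{3-[(Z)-3-hydroxy-3-methylbut-1-en-1-yl]-4-methoxy-5-(3-methylbut-2-en-1-yl)phenyl}chroman-4-one | COc1c(/C=C\C(C)(C)O)cc([C@@H]2CC(=O)c3c(O[Si](C)(C)C(C)(C)C)cc(O[Si](C)(C)C(C)(C)C)cc3O2)cc1CC=C(C)C | intermediate
20 | (S)-5,7-dihydroxy-2-{3-[(Z)-3-hydroxy-3-methylbut-1-en-1-yl]-4-methoxy-5-(3-methylbut-2-en-1-yl)phenyl}chroman-4-one (CNP0223123.2) | COc1c(/C=C\C(C)(C)O)cc([C@@H]2CC(=O)c3c(O)cc(O)cc3O2)cc1CC=C(C)C | target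

Total step count: 12 steps.
Longest linear sequence: 11 steps (steps 1–4 and 6–12, from compound 1); step 5 is a one-step side branch.

Steps most likely to fail

Step 8 (key step). The acid liberated during the acylation may loosen the benzylic C2–O1 bond, by ionisation or by retro-oxa-Michael opening and re-closure. That would erode the enantiomeric purity. Intermolecular trifluoroacetylation of the electron-rich ring may also compete with ring closure. The fallback sets out from 12 and comes back at 14, and it replaces the acylium-type electrophile by a base-buffered amide activation. The acid would be condensed with dimethylamine (Me2NH·HCl, EDCI, HOBt, N-methylmorpholine, CH2Cl2, 0 °C) to give (S)-3-(3-bromo-5-iodo-4-methoxyphenyl)-3-[3,5-bis(tert-butyldimethylsilyloxy)phenoxy]-N,N-dimethylpropanamide F1. Activation with Tf2O and 2-fluoropyridine (CH2Cl2, −78 → 0 °C) should let the same ortho carbon of ring A attack the iminium-type electrophile, in an intramolecular Vilsmeier–Haack-type acylation. This would give (S)-N-[2-(3-bromo-5-iodo-4-methoxyphenyl)-5,7-bis(tert-butyldimethylsilyloxy)chroman-4-ylidene]-N-methylmethanaminium triflate F2. Hydrolysis with aqueous NaHCO3 in THF should release ketone 14 without the substrate meeting a strong protic acid.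

Step 6. The oxyphosphonium intermediate may lose a proton from the carbon next to the ester and eliminate to the cinnamate instead of being displaced, and any ionisation would erode the inversion. The fallback sets out from 7 and comes back at 12, and it removes the acidifying carbonyl before the Mitsunobu step. Reduction with LiBH4 (THF, 0 °C → rt) would give (R)-1-(3-bromo-5-iodo-4-methoxyphenyl)propane-1,3-diol F3. Selective acylation of the primary hydroxyl (PivCl, pyridine, CH2Cl2, −20 °C) would give (R)-3-(3-bromo-5-iodo-4-methoxyphenyl)-3-hydroxypropyl pivalate F4. Mitsunobu coupling with 9 under the conditions of step 6 should then proceed with clean inversion to (S)-3-(3-bromo-5-iodo-4-methoxyphenyl)-3-[3,5-bis(tert-butyldimethylsilyloxy)phenoxy]propyl pivalate F5. Reductive removal of the pivalate (iBu2AlH, CH2Cl2, −78 °C) would give (S)-3-(3-bromo-5-iodo-4-methoxyphenyl)-3-[3,5-bis(tert-butyldimethylsilyloxy)phenoxy]propan-1-ol F6. Oxidation with TEMPO and PhI(OAc)2 in MeCN–water would pass through (S)-3-(3-bromo-5-iodo-4-methoxyphenyl)-3-[3,5-bis(tert-butyldimethylsilyloxy)phenoxy]propanal F7, which is not isolated, and should end at acid 12.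

Step 10. The prenyl group may be transferred through its substituted terminus, giving the 1,1-dimethylallyl isomer, or the double bond may migrate into conjugation during the hot coupling. The fallback sets out from 16 and comes back at 18, and it separates C–C coupling from construction of the trisubstituted alkene. Stille coupling with allyltributylstannane (Pd(PPh3)4, toluene, 100 °C), where no allylic regiochemistry is at stake, would give (S)-2-[3-allyl-5-(3-hydroxy-3-methylbut-1-yn-1-yl)-4-methoxyphenyl]-5,7-bis(tert-butyldimethylsilyloxy)chroman-4-one F8. Olefin cross-metathesis with 2-methyl-2-butene as co-solvent (second-generation Grubbs catalyst RuCl2(=CHPh)(H2IMes)(PCy3), CH2Cl2, 40 °C) should then convert the allyl group into the prenyl group of 18. The internal alkyne is flanked by a quaternary carbinol carbon and an ortho-substituted arene, so it should be too hindered to enter enyne metathesis.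

Further compounds
F1 | step 8 | (S)-3-(3-bromo-5-iodo-4-methoxyphenyl)-3-[3,5-bis(tert-butyldimethylsilyloxy)phenoxy]-N,N-dimethylpropanamide | COc1c(I)cc([C@@H](Oc2cc(O[Si](C)(C)C(C)(C)C)cc(O[Si](C)(C)C(C)(C)C)c2)CC(=O)N(C)C)cc1Br
F2 | step 8 | (S)-N-[2-(3-bromo-5-iodo-4-methoxyphenyl)-5,7-bis(tert-butyldimethylsilyloxy)chroman-4-ylidene]-N-methylmethanaminium triflate | COc1c(I)cc([C@@H]2CC(=[N+](C)C)c3c(O[Si](C)(C)C(C)(C)C)cc(O[Si](C)(C)C(C)(C)C)cc3O2)cc1Br.[O-]S(=O)(=O)C(F)(F)F
F3 | step 6 | (R)-1-(3-bromo-5-iodo-4-methoxyphenyl)propane-1,3-diol | COc1c(I)cc([C@H](O)CCO)cc1Br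
F4 | step 6 | (R)-3-(3-bromo-5-iodo-4-methoxyphenyl)-3-hydroxypropyl pivalate | COc1c(I)cc([C@H](O)CCOC(=O)C(C)(C)C)cc1Br
F5 | step 6 | (S)-3-(3-bromo-5-iodo-4-methoxyphenyl)-3-[3,5-bis(tert-butyldimethylsilyloxy)phenoxy]propyl pivalate | COc1c(I)cc([C@@H](Oc2cc(O[Si](C)(C)C(C)(C)C)cc(O[Si](C)(C)C(C)(C)C)c2)CCOC(=O)C(C)(C)C)cc1Br
F6 | step 6 | (S)-3-(3-bromo-5-iodo-4-methoxyphenyl)-3-[3,5-bis(tert-butyldimethylsilyloxy)phenoxy]propan-1-ol | COc1c(I)cc([C@@H](Oc2cc(O[Si](C)(C)C(C)(C)C)cc(O[Si](C)(C)C(C)(C)C)c2)CCO)cc1Br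
F7 | step 6 | (S)-3-(3-bromo-5-iodo-4-methoxyphenyl)-3-[3,5-bis(tert-butyldimethylsilyloxy)phenoxy]propanal | COc1c(I)cc([C@@H](Oc2cc(O[Si](C)(C)C(C)(C)C)cc(O[Si](C)(C)C(C)(C)C)c2)CC=O)cc1Br
F8 | step 10 | (S)-2-[3-allyl-5-(3-hydroxy-3-methylbut-1-yn-1-yl)-4-methoxyphenyl]-5,7-bis(tert-butyldimethylsilyloxy)chroman-4-one | COc1c(C#CC(C)(C)O)cc([C@@H]2CC(=O)c3c(O[Si](C)(C)C(C)(C)C)cc(O[Si](C)(C)C(C)(C)C)cc3O2)cc1CC=C
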